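A direct plan would assemble the 2-arylbenzofuran from two halogenated arenes and add the prenyl groups last: Sonogashira coupling of the alkyne A1 (2,4-dibromo-3-ethynyl-1,5-dimethoxybenzene) with the iodoresorcinol A2 (2-bromo-4-iodobenzene-1,3-diol) and ring closure in the same flask, O-demethylation to the tribromotriol A3, and a threefold coupling of A3 with the prenylboronic ester A4. Its weakest steps would be:
- the threefold prenyl cross-coupling on free ortho-bromophenols, which would need three successive linear-selective events at flanked positions and has no close precedent;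
- the coupling and cyclisation of an alkyne set between two ortho bromines, in which zerovalent palladium would have to choose one C–I bond over three C–Br bonds;
- the boron tribromide demethylation, which would add length without adding complexity.

Ring B is a resorcinol with the alternating oxygen pattern of a polyketide (O at C3 and C5) and a mirror plane through C1 and C4. The route would therefore rest on a biomimetic [5+1] disconnection: C1, the carbon bonded to benzofuran C2, would come from the ester carbon of a benzofuran-2-carboxylate, and C2 to C6 with both prenyl groups from acetylacetone alkylated at both ends. Claisen acylation would give a 1,3,5-triketone, and the key aldol folding would close and aromatise ring B, creating the hindered biaryl junction and the free resorcinol at once. No halogenated core, no prenyl cross-coupling on free phenols and no boron halide demethylation would be needed.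

Key step: step 8

Assumption: compound 1 is taken as commercially available (it is otherwise one step from resorcinol). The target has no stereocentre and its alkenes have no E/Z isomerism, so no stereocontrol is required.

Step 1
Reactants: 1 1,3-bis(methoxymethoxy)benzene; 2 1-bromo-3-methylbut-2-ene (prenyl bromide)
Product: 4 1,3-bis(methoxymethoxy)-2-(3-methylbut-2-en-1-yl)benzene, via aryllithium 3 (not isolated)
Conditions: n-BuLi (1.1 equiv), THF, 0 °C → rt; CuI (10 mol %), then 2 (1.2 equiv), −30 °C → rt
Reagents that add atoms: none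
Why: Directed ortho metalation at C2, where both MOM oxygens bind lithium, followed by copper-catalysed SN2 allylation of the aryl–metal at the primary carbon of prenyl bromide, should give the linear prenyl group; no stereocentre is formed.

Step 2
Reactants: 4 1,3-bis(methoxymethoxy)-2-(3-methylbut-2-en-1-yl)benzene
Product: 6 2,4-bis(methoxymethoxy)-3-(3-methylbut-2-en-1-yl)benzaldehyde, via aryllithium 5 (not isolated)
Conditions: n-BuLi (1.2 equiv), TMEDA (1.2 equiv), THF, −20 → 0 °C; DMF (2 equiv), 0 °C → rt; H2O
Reagents that add atoms: N,N-dimethylformamide, CN(C)C=O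
Why: A second directed ortho metalation, now at C4 next to one MOM ether because C2 is occupied, and formylation of the aryllithium with DMF should give the aldehyde; ring lithiation is expected to outrun deprotonation of the benzylic CH2 under these kinetic conditions.

Step 3
Reactants: 6 2,4-bis(methoxymethoxy)-3-(3-methylbut-2-en-1-yl)benzaldehyde
Product: 7 2-hydroxy-4-(methoxymethoxy)-3-(3-methylbut-2-en-1-yl)benzaldehyde
Conditions: HCl (0.3 M in MeOH), 0 °C → rt, stopped when 6 is consumed
Reagents that add atoms: none
Why: Acid-catalysed methanolysis of a MOM acetal, expected to be faster at O2 because the phenol set free there is held in a hydrogen bond to the formyl oxygen, while dilute acid at low temperature should leave the second acetal and the prenyl alkene intact.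

Step 4
Reactants: 7 2-hydroxy-4-(methoxymethoxy)-3-(3-methylbut-2-en-1-yl)benzaldehyde; 8 methyl bromoacetate
Product: 11 methyl 6-(methoxymethoxy)-7-(3-methylbut-2-en-1-yl)-1-benzofuran-2-carboxylate, via aryloxyacetate 9 (not isolated), via hydroxydihydrobenzofuran 10 (not isolated)
Conditions: K2CO3 (3 equiv), DMF, 60 °C then 110 °C
Reagents that add atoms: none
Why: Williamson O-alkylation of the phenoxide and, on heating, intramolecular aldol condensation of the aryloxyacetate enolate with the ortho formyl group (Rap–Stoermer-type benzofuran synthesis) should close the furan ring by its C2–C3 bond and aromatise it by loss of water.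

Step 5
Reactants: 12 pentane-2,4-dione (acetylacetone); 2 1-bromo-3-methylbut-2-ene (prenyl bromide)
Product: 13 8-methylnon-7-ene-2,4-dione
Conditions: LiN(iPr)2 (2.1 equiv), THF, 0 °C; 2 (1.0 equiv), −78 → 0 °C; aq. HCl
Reagents that add atoms: none
Why: γ-Alkylation of a β-diketone dianion: the terminal carbanion is far more nucleophilic than the central diketonate carbon, so one equivalent of prenyl bromide should be taken up by SN2 at one methyl group only.

Step 6
Reactants: 13 8-methylnon-7-ene-2,4-dione; 2 1-bromo-3-methylbut-2-ene (prenyl bromide)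
Product: 14 2,12-dimethyltrideca-2,11-diene-6,8-dione
Conditions: LiN(iPr)2 (2.1 equiv), THF, 0 °C; 2 (1.05 equiv), −78 → 0 °C; aq. HCl
Reagents that add atoms: none
Why: Second γ-alkylation of a β-diketone dianion: the kinetic dianion should form at the remaining methyl group, which is less hindered than the substituted C5 methylene, and its SN2 reaction with prenyl bromide should put the second prenyl group at the other end of the diketone.

Step 7
Reactants: 14 2,12-dimethyltrideca-2,11-diene-6,8-dione; 11 methyl 6-(methoxymethoxy)-7-(3-methylbut-2-en-1-yl)-1-benzofuran-2-carboxylate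
Product: 15 1-[6-(methoxymethoxy)-7-(3-methylbut-2-en-1-yl)-1-benzofuran-2-yl]-9-methyl-2-(3-methylbut-2-en-1-yl)dec-8-ene-1,3,5-trione (racemic)
Conditions: 14 (2.2 equiv), LiN(iPr)2 (4.4 equiv), THF, 0 °C; then 11 (1.0 equiv), −78 → 0 °C; AcOH
Reagents that add atoms: none
Why: Claisen-type acylation of the β-diketone dianion at its terminal carbanion by the non-enolisable hetaryl ester; the second equivalent of dianion deprotonates the more acidic triketone as it forms and so prevents a second addition, and the new C2 centre is a racemic, epimerisable β-diketone carbon that step 8 removes.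

Step 8
Reactants: 15 1-[6-(methoxymethoxy)-7-(3-methylbut-2-en-1-yl)-1-benzofuran-2-yl]-9-methyl-2-(3-methylbut-2-en-1-yl)dec-8-ene-1,3,5-trione
Product: 18 5-[6-(methoxymethoxy)-7-(3-methylbut-2-en-1-yl)-1-benzofuran-2-yl]-4,6-bis(3-methylbut-2-en-1-yl)benzene-1,3-diol, via aldol 16 (not isolated), via cyclohexenedione 17 (not isolated)
Conditions: KOH (2 M in H2O)/MeOH/THF, argon, rt → 55 °C; then 1 M HCl to pH 5
Reagents that add atoms: none
Why: Intramolecular aldol condensation and aromatisation of a 1,3,5-triketone, the laboratory counterpart of polyketide folding (closest known type: base-mediated cyclisation of 2,4,6-triketones to orcinol-type resorcinols). In aqueous hydroxide 15 should exist as the C3–C5 diketonate, because enolisation across C1–C3 is disfavoured by allylic strain from the C2 prenyl group, so the aroyl carbonyl C1 stays electrophilic while the diketonate resists retro-Claisen cleavage. Reversible deprotonation at C6 then gives the carbanion that adds to C1 in a 6-(enolendo)-exo-trig closure, forming the C1–C6 bond of ring B (aldol 16); E1cB loss of water gives 17, whose enolisation to the resorcinol makes the sequence irreversible. Only one carbocyclic mode is possible, since the benzofuranyl end has no α-hydrogen and any other closure would give a four-membered ring, and a 4-pyranone formed by O-cyclisation would be reopened by hydroxide. The transient stereocentres of 15, 16 and 17 are erased on aromatisation, and the MOM ether keeps O6 from donating into the ketone as a phenoxide.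

Step 9
Reactants: 18 5-[6-(methoxymethoxy)-7-(3-methylbut-2-en-1-yl)-1-benzofuran-2-yl]-4,6-bis(3-methylbut-2-en-1-yl)benzene-1,3-diol
Product: 19 5-[6-hydroxy-7-(3-methylbut-2-en-1-yl)-1-benzofuran-2-yl]-4,6-bis(3-methylbut-2-en-1-yl)benzene-1,3-diol
Conditions: HCl (1 M in MeOH/THF), argon, rt → 35 °C
Reagents that add atoms: none
Why: Acid-catalysed methanolysis of the last MOM acetal under dilute, cool conditions, which are expected to leave the three ortho-prenylphenol units uncyclised (no chroman formation); no stereocentre is involved.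

**Compound list**
1 | 1,3-bis(methoxymethoxy)benzene | COCOc1cccc(OCOC)c1 | starting material
2 | 1-bromo-3-methylbut-2-ene (prenyl bromide) | CC(C)=CCBr | starting material
3 | [2,6-bis(methoxymethoxy)phenyl]lithium | [Li]c1c(OCOC)cccc1OCOC | intermediate
4 | 1,3-bis(methoxymethoxy)-2-(3-methylbut-2-en-1-yl)benzene | COCOc1cccc(OCOC)c1CC=C(C)C | intermediate
5 | [2,4-bis(methoxymethoxy)-3-(3-methylbut-2-en-1-yl)phenyl]lithium | [Li]c1ccc(OCOC)c(CC=C(C)C)c1OCOC | intermediate
6 | 2,4-bis(methoxymethoxy)-3-(3-methylbut-2-en-1-yl)benzaldehyde | O=Cc1ccc(OCOC)c(CC=C(C)C)c1OCOC | intermediate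
7 | 2-hydroxy-4-(methoxymethoxy)-3-(3-methylbut-2-en-1-yl)benzaldehyde | O=Cc1ccc(OCOC)c(CC=C(C)C)c1O | intermediate
8 | methyl bromoacetate | COC(=O)CBr | starting material
9 | methyl 2-[6-formyl-3-(methoxymethoxy)-2-(3-methylbut-2-en-1-yl)phenoxy]acetate | COC(=O)COc1c(C=O)ccc(OCOC)c1CC=C(C)C | intermediate
10 | methyl 3-hydroxy-6-(methoxymethoxy)-7-(3-methylbut-2-en-1-yl)-2,3-dihydro-1-benzofuran-2-carboxylate (racemic mixture of diastereomers) | COC(=O)C1Oc2c(CC=C(C)C)c(OCOC)ccc2C1O | intermediate
11 | methyl 6-(methoxymethoxy)-7-(3-methylbut-2-en-1-yl)-1-benzofuran-2-carboxylate | COC(=O)c1cc2ccc(OCOC)c(CC=C(C)C)c2o1 | intermediate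
12 | pentane-2,4-dione (acetylacetone) | CC(=O)CC(C)=O | starting material
13 | 8-methylnon-7-ene-2,4-dione | CC(=O)CC(=O)CCC=C(C)C | intermediate
14 | 2,12-dimethyltrideca-2,11-diene-6,8-dione | CC(C)=CCCC(=O)CC(=O)CCC=C(C)C | intermediate
15 | 1-[6-(methoxymethoxy)-7-(3-methylbut-2-en-1-yl)-1-benzofuran-2-yl]-9-methyl-2-(3-methylbut-2-en-1-yl)dec-8-ene-1,3,5-trione (racemic) | COCOc1ccc2cc(C(=O)C(CC=C(C)C)C(=O)CC(=O)CCC=C(C)C)oc2c1CC=C(C)C | intermediate
16 | 5-hydroxy-5-[6-(methoxymethoxy)-7-(3-methylbut-2-en-1-yl)-1-benzofuran-2-yl]-4,6-bis(3-methylbut-2-en-1-yl)cyclohexane-1,3-dione (mixture of stereoisomers) | O=C1CC(=O)C(CC=C(C)C)C(O)(c2cc3ccc(OCOC)c(CC=C(C)C)c3o2)C1CC=C(C)C | intermediate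
17 | 5-[6-(methoxymethoxy)-7-(3-methylbut-2-en-1-yl)-1-benzofuran-2-yl]-4,6-bis(3-methylbut-2-en-1-yl)cyclohex-4-ene-1,3-dione (racemic) | O=C1CC(=O)C(CC=C(C)C)=C(c2cc3ccc(OCOC)c(CC=C(C)C)c3o2)C1CC=C(C)C | intermediate
18 | 5-[6-(methoxymethoxy)-7-(3-methylbut-2-en-1-yl)-1-benzofuran-2-yl]-4,6-bis(3-methylbut-2-en-1-yl)benzene-1,3-diol | COCOc1ccc2cc(-c3c(CC=C(C)C)c(O)cc(O)c3CC=C(C)C)oc2c1CC=C(C)C | intermediate
19 | 5-[6-hydroxy-7-(3-methylbut-2-en-1-yl)-1-benzofuran-2-yl]-4,6-bis(3-methylbut-2-en-1-yl)benzene-1,3-diol | CC(C)=CCc1c(O)cc(O)c(CC=C(C)C)c1-c1cc2ccc(O)c(CC=C(C)C)c2o1 | target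

Total step count: 9. Longest linear sequence: 7 steps (steps 1, 2, 3, 4, 7, 8 and 9); steps 5 and 6 make the second fragment.

Steps most likely to fail:

Step 8. The terminal methylene may enolise too rarely for the aldol to compete, so that the triketone would be recovered or slowly degraded. The nucleophile would then be activated as a β-keto acid. Setting out from 15, its trianion (LiN(iPr)2, 3.3 equiv, THF) would be carboxylated with CO2 at the terminal carbanion to give the trioxoheptanoic acid F1. In aqueous KOH or a pH 9 buffer its doubly activated C2 should add to the aryl ketone, the well-known aldol mode of 3,5,7-trioxoalkanoic acids, to give the hydroxy keto acid F2. This would lose water towards the other prenyl-bearing carbon and then CO2 as a β-keto acid, and so come back to the route at 18.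

Step 7. Proton transfer between the hindered secondary carbanion and the product, or slow addition to the ester, may stop the acylation. The carbonyl carbon would then be joined at the aldehyde level. Setting out from 11, reduction with iBu2AlH would give the alcohol F3 and oxidation with MnO2 the aldehyde F4. The dianion of 14 adds to aldehydes at its terminal carbon and should give the hydroxy diketone F5 (mixture of diastereomers), and oxidation with Dess–Martin periodinane would come back to the route at 15.

Step 3. Site selectivity between the two acetals may be poor. Both would then be cleaved and the site chosen in the other direction. Setting out from 6, methanolic HCl at 40 °C would give the dihydroxy aldehyde F6. Chloromethyl methyl ether with K2CO3 in acetone should then etherify only O4, because O2–H is tied up in the hydrogen bond to the formyl group, and so come back to the route at 7.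

**Further compounds**
F1 | step 8 | 7-[6-(methoxymethoxy)-7-(3-methylbut-2-en-1-yl)-1-benzofuran-2-yl]-2,6-bis(3-methylbut-2-en-1-yl)-3,5,7-trioxoheptanoic acid | COCOc1ccc2cc(C(=O)C(CC=C(C)C)C(=O)CC(=O)C(CC=C(C)C)C(O)=O)oc2c1CC=C(C)C
F2 | step 8 | 2-hydroxy-2-[6-(methoxymethoxy)-7-(3-methylbut-2-en-1-yl)-1-benzofuran-2-yl]-1,3-bis(3-methylbut-2-en-1-yl)-4,6-dioxocyclohexane-1-carboxylic acid | OC(=O)C1(CC=C(C)C)C(=O)CC(=O)C(CC=C(C)C)C1(O)c1cc2ccc(OCOC)c(CC=C(C)C)c2o1
F3 | step 7 | [6-(methoxymethoxy)-7-(3-methylbut-2-en-1-yl)-1-benzofuran-2-yl]methanol | OCc1cc2ccc(OCOC)c(CC=C(C)C)c2o1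
F4 | step 7 | 6-(methoxymethoxy)-7-(3-methylbut-2-en-1-yl)-1-benzofuran-2-carbaldehyde | O=Cc1cc2ccc(OCOC)c(CC=C(C)C)c2o1
F5 | step 7 | 1-hydroxy-1-[6-(methoxymethoxy)-7-(3-methylbut-2-en-1-yl)-1-benzofuran-2-yl]-9-methyl-2-(3-methylbut-2-en-1-yl)dec-8-ene-3,5-dione | COCOc1ccc2cc(C(O)C(CC=C(C)C)C(=O)CC(=O)CCC=C(C)C)oc2c1CC=C(C)C
F6 | step 3 | 2,4-dihydroxy-3-(3-methylbut-2-en-1-yl)benzaldehyde | O=Cc1ccc(O)c(CC=C(C)C)c1O
A1 | direct plan | 2,4-dibromo-3-ethynyl-1,5-dimethoxybenzene | COc1cc(OC)c(Br)c(C#C)c1Br
A2 | direct plan | 2-bromo-4-iodobenzene-1,3-diol | Oc1ccc(I)c(O)c1Br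
A3 | direct plan | 4,6-dibromo-5-(7-bromo-6-hydroxy-1-benzofuran-2-yl)benzene-1,3-diol | Oc1cc(O)c(Br)c(-c2cc3ccc(O)c(Br)c3o2)c1Br
A4 | direct plan | 4,4,5,5-tetramethyl-2-(3-methylbut-2-en-1-yl)-1,3,2-dioxaborolane | CC(C)=CCB1OC(C)(C)C(C)(C)O1
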